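G.L is the product I count here, in two flasks with the same charge that differ in their time of reading.

| setting | south | north |
|---|---|---|
| G | 0.20 M | 0.20 M |
| E | 0.200 M | 0.200 M |
| time | 30 h | 50 h |

    E ⇌ L, rate k1*(cs1 - [L]) while solid is left; crystals form when [L] > cs1 (cs1 = 44 mM, k1 = 0.375 h⁻¹)
    G + 2 L → D (k2 = 0.173 M⁻² h⁻¹)
    G + L → G.L (k3 = 0.0829 M⁻¹ h⁻¹)

* which of the two there is more of at the end, south (G.L / D)
* which of the two there is more of at the end, north (G.L / D)
* G.L at the end, in percent of the G charged, south
* G.L at the end, in percent of the G charged, north

Solid E can feed L at up to 16.5 mM h⁻¹. With L at its solubility, the two steps use L at 0.863 mM h⁻¹, so the highest feed is far faster than that use, and L climbs until feed and use balance. I find that level by going round. With L at 44 mM, the use calls for a shortfall of 2.30 mM below solubility, which gives 41.7 mM. Put back, this lowers the use a little and gives 41.8 mM. This is the quantity I carry: the working level of L, at which dissolving balances the use by both steps with G as charged.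

L approaches that level with a time constant of about 2.67 h, which is short beside the south run, so I count that time as a delay. I expect solid to be left at the end of north, since I reckon that flask needs about 87.2 mM of E, less than the 0.200 M charged.

At this level G falls by a pseudo-first-order law with constant 0.00377 h⁻¹, and 92.0% of what reacts becomes G.L. The selectivity factor, G.L per D, is 11.5. South and north therefore run on the same clock, and north simply reads it later. The share of G gone after the delay, times that 92.0%, gives me 9.01% of G.L in south and 15.0% in north.

The forecast says “L sits in quasi-steady state just below saturation”. It names G.L as the larger in south and G.L in north, with 9% and 15.1%; its north figure is higher than mine.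

G.L ends at 9.07% in south and 15.1% in north, more than D at 0.755% and 1.29%. North stands 6.1 percentage points higher because of its longer time: at south's time the same flask gives 9.07%, and L reads 0.0422 M at the end of north. For south left until 3.0 d, the same working level gives 21.2%. That flask reads G.L 21.3%, with D at 1.83%.

The numbers are made up; what happens was integrated by code.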